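**Retrosynthetic overview**
- The two phenols are unmasked last from aryl pivalates; no skeletal bond is made at that stage.
- Ring B (O–C7'–C8'–C8–C9) is closed second, by anti iodoetherification of an (E)-styrenyl alkene and bridgehead deiodination (C7'–O bond; sets C7' and C8').
- Ring A (O–C7–C8–C8'–C9') is closed first, in the key step: Sharpless mono-epoxidation of a C2-symmetric (Z,Z)-2,3-bis(arylmethylidene)butane-1,4-diol, then invertive 5-endo opening of the oxirane (C7–O bond; sets C8 and C7).
- The dienediol comes from homocoupling (C8–C8' bond) of an (E)-2-stannyl-3-arylallyl alcohol, made by syn-hydrostannation of an aryl propargyl alcohol, itself from Sonogashira coupling of pivaloylated 4-bromoguaiacol with propargyl alcohol.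

Reading of the target and assumption: the SMILES is (3S,3aS,6R,6aR), with bridgehead OH and H cis and both aryl groups trans to the adjacent bridgehead substituent (endo); lignan numbering is used (C7/C7' benzylic, C8/C8' ring fusion with OH on C8, C9/C9' OCH2), and all starting materials and reagents are taken as purchased.

**Step 1**
Reactants: 1 4-bromo-2-methoxyphenol
Product: 2 4-bromo-2-methoxyphenyl 2,2-dimethylpropanoate
Conditions: PivCl (1.1 equiv), Et3N (1.5 equiv), DMAP (5 mol%), CH2Cl2, 0 °C to rt
Reagents that add atoms: pivaloyl chloride, CC(C)(C)C(Cl)=O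
Why: DMAP-catalysed O-acylation gives a hindered, electron-withdrawing aryl ester that survives all later steps and keeps both benzylic positions from ionising (needed for the stereospecific ring closures); no stereocentre is formed.

**Step 2**
Reactants: 2 4-bromo-2-methoxyphenyl 2,2-dimethylpropanoate; 3 prop-2-yn-1-ol
Product: 4 4-(3-hydroxyprop-1-yn-1-yl)-2-methoxyphenyl 2,2-dimethylpropanoate
Conditions: PdCl2(PPh3)2 (3 mol%), CuI (5 mol%), Et3N/THF 1:1 (degassed), 65 °C
Reagents that add atoms: none
Why: Sonogashira coupling (oxidative addition of the aryl bromide to zerovalent palladium, transmetalation from the copper acetylide, reductive elimination) tolerates the free propargylic alcohol and the pivalate; no stereocentre is formed.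

**Step 3**
Reactants: 4 4-(3-hydroxyprop-1-yn-1-yl)-2-methoxyphenyl 2,2-dimethylpropanoate
Product: 5 4-[(1E)-3-hydroxy-2-(tributylstannyl)prop-1-en-1-yl]-2-methoxyphenyl 2,2-dimethylpropanoate
Conditions: Bu3SnH (1.2 equiv, slow addition), PdCl2(PPh3)2 (2 mol%), THF, 0 °C to rt
Reagents that add atoms: tributyltin hydride, CCCC[SnH](CCCC)CCCC
Why: Palladium-catalysed hydrostannation is a syn addition in which tin goes to the alkyne carbon next to CH2OH (directed by the propargylic oxygen, reinforced by the aryl group), so the aryl group ends up cis to CH2OH, the geometry from which both endo-aryl centres are later derived; no stereocentre is formed.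

**Step 4**
Reactants: 5 4-[(1E)-3-hydroxy-2-(tributylstannyl)prop-1-en-1-yl]-2-methoxyphenyl 2,2-dimethylpropanoate (two equivalents)
Product: 6 (2Z,3Z)-2,3-bis{[3-methoxy-4-(pivaloyloxy)phenyl]methylidene}butane-1,4-diol
Conditions: CuCl (2.5 equiv), DMF, rt, argon
Reagents that add atoms: none
Why: CuCl-mediated oxidative homocoupling of the alkenylstannane (tin-to-copper transmetalation, then dimerisation of the alkenylcopper) forms the C8–C8' bond with retention at both alkenes, giving the C2-symmetric (Z,Z)-dienediol; no stereocentre is formed.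

**Step 5**
Reactants: 6 (2Z,3Z)-2,3-bis{[3-methoxy-4-(pivaloyloxy)phenyl]methylidene}butane-1,4-diol
Product: 8 4-[(2S,3S,4E)-3-hydroxy-3-(hydroxymethyl)-4-{[3-methoxy-4-(pivaloyloxy)phenyl]methylidene}oxolan-2-yl]-2-methoxyphenyl 2,2-dimethylpropanoate, via epoxy alcohol 7 (not isolated)
Conditions: Ti(OiPr)4 (0.5 equiv), L-(+)-diethyl tartrate (0.6 equiv), t-BuOOH in decane (0.95 equiv), 4 Å MS, CH2Cl2, −20 °C, 24 h; then rt, 6 h
Reagents that add atoms: tert-butyl hydroperoxide, CC(C)(C)OO
Why: Sharpless asymmetric epoxidation of one of the two homotopic allylic alcohols breaks the C2 symmetry, the Ti/L-(+)-tartrate complex delivering oxygen to the face that makes the carbinol-bearing oxirane carbon C8 S (the facial sense that gives 2S epoxides from simple allylic alcohols) and syn to the Z alkene so that C7 is R, after which the Ti-bound C9' alkoxide opens the oxirane at the benzylic carbon C7 (C3-selective 5-endo SN2 opening of a 2,3-epoxy alcohol) with inversion, which makes C7 S with the aryl group trans to the new tertiary OH and closes ring A.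

**Step 6**
Reactants: 8 4-[(2S,3S,4E)-3-hydroxy-3-(hydroxymethyl)-4-{[3-methoxy-4-(pivaloyloxy)phenyl]methylidene}oxolan-2-yl]-2-methoxyphenyl 2,2-dimethylpropanoate
Product: 10 (3S,3aS,6R,6aR)-3,6-bis[3-methoxy-4-(pivaloyloxy)phenyl]tetrahydro-1H,3H-furo[3,4-c]furan-3a(4H)-ol, via bridgehead iodide 9 (not isolated)
Conditions: NIS (1.2 equiv), MeCN, 0 °C, dark; then PhMe, Bu3SnH (2.5 equiv), Et3B (0.2 equiv), air, rt
Reagents that add atoms: none
Why: 5-endo-trig iodoetherification is an anti addition in which the iodonium ion sits on the alkene face syn to the tertiary OH while the primary C9 hydroxyl attacks the benzylic carbon C7' from the opposite face, so the E alkene gives C7' with the aryl group trans to the bridgehead substituent (endo) as ring B closes, and radical-chain deiodination with Bu3SnH then puts H on the bridgehead C8', where only the cis-fused bicycle can form.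

**Step 7**
Reactants: 10 (3S,3aS,6R,6aR)-3,6-bis[3-methoxy-4-(pivaloyloxy)phenyl]tetrahydro-1H,3H-furo[3,4-c]furan-3a(4H)-ol
Product: 11 (3S,3aS,6R,6aR)-3,6-bis(4-hydroxy-3-methoxyphenyl)tetrahydro-1H,3H-furo[3,4-c]furan-3a(4H)-ol
Conditions: K2CO3 (3 equiv), MeOH, 0 °C to rt; aq NH4Cl work-up (no strong acid)
Reagents that add atoms: none
Why: Base-mediated transesterification (methanolysis) of the two aryl pivalates frees the phenols at room temperature without ionising the acid-sensitive endo benzylic ethers, so all four stereocentres are untouched.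

**Compound list**
1 | 4-bromo-2-methoxyphenol | COc1cc(Br)ccc1O | starting material
2 | 4-bromo-2-methoxyphenyl 2,2-dimethylpropanoate | COc1cc(Br)ccc1OC(=O)C(C)(C)C | intermediate
3 | prop-2-yn-1-ol | C#CCO | starting material
4 | 4-(3-hydroxyprop-1-yn-1-yl)-2-methoxyphenyl 2,2-dimethylpropanoate | COc1cc(C#CCO)ccc1OC(=O)C(C)(C)C | intermediate
5 | 4-[(1E)-3-hydroxy-2-(tributylstannyl)prop-1-en-1-yl]-2-methoxyphenyl 2,2-dimethylpropanoate (aryl cis to CH2OH) | OC/C(=C\c1ccc(OC(=O)C(C)(C)C)c(OC)c1)[Sn](CCCC)(CCCC)CCCC | intermediate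
6 | (2Z,3Z)-2,3-bis{[3-methoxy-4-(pivaloyloxy)phenyl]methylidene}butane-1,4-diol (each aryl cis to its CH2OH) | OC/C(=C\c1ccc(OC(=O)C(C)(C)C)c(OC)c1)/C(=C/c1ccc(OC(=O)C(C)(C)C)c(OC)c1)/CO | intermediate
7 | mono-epoxide of 6: 4-[(2R,3S)-3-(hydroxymethyl)-3-{(1E)-3-hydroxy-1-[3-methoxy-4-(pivaloyloxy)phenyl]prop-1-en-2-yl}oxiran-2-yl]-2-methoxyphenyl 2,2-dimethylpropanoate (aryl and CH2OH cis on the oxirane) | OC[C@@]1(O[C@@H]1c2ccc(OC(=O)C(C)(C)C)c(OC)c2)/C(=C/c2ccc(OC(=O)C(C)(C)C)c(OC)c2)CO | intermediate (not isolated)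
8 | 4-[(2S,3S,4E)-3-hydroxy-3-(hydroxymethyl)-4-{[3-methoxy-4-(pivaloyloxy)phenyl]methylidene}oxolan-2-yl]-2-methoxyphenyl 2,2-dimethylpropanoate (2-aryl trans to 3-OH) | OC[C@]1(O)[C@H](c2ccc(OC(=O)C(C)(C)C)c(OC)c2)OC/C1=C\c3ccc(OC(=O)C(C)(C)C)c(OC)c3 | intermediate
9 | 6a-iodo analogue of 10 (iodine on the bridgehead carbon, cis to the 3a-hydroxyl; both aryl groups endo) | COc1cc([C@@H]2OC[C@@]3(O)[C@]2(I)CO[C@H]3c2ccc(OC(=O)C(C)(C)C)c(OC)c2)ccc1OC(=O)C(C)(C)C | intermediate (not isolated)
10 | (3S,3aS,6R,6aR)-3,6-bis[3-methoxy-4-(pivaloyloxy)phenyl]tetrahydro-1H,3H-furo[3,4-c]furan-3a(4H)-ol | COc1cc([C@@H]2OC[C@@]3(O)[C@@H]2CO[C@H]3c2ccc(OC(=O)C(C)(C)C)c(OC)c2)ccc1OC(=O)C(C)(C)C | intermediate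
11 | (3S,3aS,6R,6aR)-3,6-bis(4-hydroxy-3-methoxyphenyl)tetrahydro-1H,3H-furo[3,4-c]furan-3a(4H)-ol | COc1cc([C@@H]2OC[C@@]3(O)[C@@H]2CO[C@H]3c2ccc(O)c(OC)c2)ccc1O | target

**Totals**
Total step count: 7. Longest linear sequence: 7 steps (1 to 11).

**Steps most likely to fail, each with a fallback**

Step 5 is the weakest step, for three reasons:
- Both allylic alcohols of 6 are equally reactive, so mono- versus bis-epoxidation is statistical unless ring closure is faster than the second epoxidation.
- Allylic alcohols with a cis aryl group are the slow, less selective substrate class, so the ee may need upgrading by crystallisation of 8 or 10.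
- The oxirane carbon C8 is allylic, so ionisation or SN2' closure at C8 can compete with the wanted attack at C7.

Fallback: setting out from 6, both alkenes are epoxidised on purpose (Ti(OiPr)4 1.2 equiv, L-(+)-diethyl tartrate 1.4 equiv, t-BuOOH 3 equiv, CH2Cl2, −20 °C) to give the C2-symmetric bis-epoxide F1, in which no alkene is left to activate the tertiary C–O bond and the second epoxidation raises the ee. Ti(OiPr)4 at rt then drives both invertive 5-endo openings to the 3a,6a-diol F2 with both aryl groups endo. The cis-diol is closed to the cyclic thionocarbonate F3 (1,1'-thiocarbonyldiimidazole, DMAP, PhMe, 100 °C). Bu3SnH/AIBN (PhMe, 100 °C) cleaves one of the two homotopic bridgehead C–O bonds (Barton–McCombie-type deoxygenation); the bridgehead radical takes H to give the cis-fused ring, and the residual thiocarbonate leaves the other oxygen as COS on aqueous work-up. The route is rejoined at 10.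

Step 6 may fail if the 5-endo closure is slow, if the tertiary allylic alcohol undergoes a semipinacol shift on the iodonium ion, or if an open benzylic cation erodes the anti stereospecificity.

Fallback: setting out from 8, hydroboration–oxidation (BH3·THF 4 equiv, THF, 0 °C to rt; then NaOH, H2O2) adds H to C8' from the face syn to the tertiary OH and OH to the benzylic carbon, giving the triol F4. MnO2 (CH2Cl2, rt) oxidises only the benzylic alcohol to the aryl ketone F5, which closes onto the primary hydroxyl as the cis-fused hemiketal F6. Et3SiH/BF3·OEt2 (CH2Cl2, −78 °C) reduces the derived oxocarbenium ion from the convex face, which places the aryl group endo and comes back to the route at 10.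

Step 4 may fail because tributylstannanes couple more slowly than trimethylstannanes with CuCl, and protodestannylation can compete. (The minor regioisomer from step 3 must be removed before this step.)

Fallback: setting out from 5, iododestannylation (I2, CH2Cl2, 0 °C) gives the vinyl iodide F7 with retention of geometry. A Stille cross-coupling of F7 with a second equivalent of 5 (Pd2(dba)3 2.5 mol%, AsPh3 10 mol%, CuI 10 mol%, DMF, 40 °C) makes the same C8–C8' bond with both alkene geometries retained and comes back to the route at 6.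

**Further compounds**
F1 | step 5 | (2S,2'S,3R,3'R)-2,2'-bis(hydroxymethyl)-3,3'-bis[3-methoxy-4-(pivaloyloxy)phenyl]-2,2'-bioxirane | OC[C@@]1(O[C@@H]1c2ccc(OC(=O)C(C)(C)C)c(OC)c2)[C@@]3(CO)O[C@@H]3c4ccc(OC(=O)C(C)(C)C)c(OC)c4
F2 | step 5 | (3S,3aS,6S,6aS)-3,6-bis[3-methoxy-4-(pivaloyloxy)phenyl]tetrahydro-1H,3H-furo[3,4-c]furan-3a,6a-diol | COc1cc([C@@H]2OC[C@@]3(O)[C@]2(O)CO[C@H]3c2ccc(OC(=O)C(C)(C)C)c(OC)c2)ccc1OC(=O)C(C)(C)C
F3 | step 5 | cyclic 3a,6a-thionocarbonate of F2 | COc1cc([C@@H]2OC[C@@]3(OC(=S)O4)[C@]24CO[C@H]3c2ccc(OC(=O)C(C)(C)C)c(OC)c2)ccc1OC(=O)C(C)(C)C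
F4 | step 6 | triol from hydroboration–oxidation of 8 (H on C8' cis to the tertiary OH; benzylic OH on C7') | OC[C@]1(O)[C@H](c2ccc(OC(=O)C(C)(C)C)c(OC)c2)OC[C@@H]1[C@H](O)c3ccc(OC(=O)C(C)(C)C)c(OC)c3
F5 | step 6 | aryl ketone from benzylic oxidation of F4 | OC[C@]1(O)[C@H](c2ccc(OC(=O)C(C)(C)C)c(OC)c2)OC[C@@H]1C(=O)c3ccc(OC(=O)C(C)(C)C)c(OC)c3
F6 | step 6 | cis-fused bicyclic hemiketal of F5 (6-hydroxy analogue of 10; anomeric centre as a mixture) | COc1cc(C2(O)OC[C@@]3(O)[C@@H]2CO[C@H]3c2ccc(OC(=O)C(C)(C)C)c(OC)c2)ccc1OC(=O)C(C)(C)C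
F7 | step 4 | 4-[(1E)-3-hydroxy-2-iodoprop-1-en-1-yl]-2-methoxyphenyl 2,2-dimethylpropanoate (aryl cis to CH2OH) | OC/C(I)=C\c1ccc(OC(=O)C(C)(C)C)c(OC)c1
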